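## Retrosynthetic overview
1. 14 ⇒ 13: the three phenols are unmasked last by hydrogenolysis of their benzyl ethers.
2. 13 ⇒ 9: the acetate C–O bond and the C5 carbinol come in one operation from a β-peroxy ketone and acetaldehyde (reductive Evans–Tishchenko). The ester lands only on the C3 oxygen, and C5 is set 1,3-anti.
3. 9 ⇒ 8: key disconnection, the C3–O bond, made by catalytic asymmetric conjugate peroxidation of the E-enone.
4. 8 ⇒ 2 + 6: cross-aldol condensation, with 2 from raspberry ketone 1 and 6 from dihydrocaffeic acid 3.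
5. No ring is formed. Both benzene rings are bought with 1 and 3.

Numbering note: positions are given in target numbering (C1 at the catechol ring, C3 acetate carbon, C5 carbinol carbon, C7 at the 4-hydroxyphenyl ring). Systematic names of the ketones count from the other end. The target is (3R,5R), the 1,3-anti series.

Assumption: the quinine-derived amine of step 5 is taken to deliver the peroxide to the Re face of C3. If a Mosher check shows the opposite, the quinidine-derived pseudo-enantiomer is used and nothing else changes.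

## Route

Step 1
Reactants: 1 4-(4-hydroxyphenyl)butan-2-one (raspberry ketone)
Product: 2 4-[4-(benzyloxy)phenyl]butan-2-one
Conditions: BnBr (1.1 equiv), K2CO3 (1.5 equiv), acetone, reflux
Reagents that add atoms: benzyl bromide, BrCc1ccccc1
Why: Williamson ether synthesis; the phenoxide displaces bromide by SN2 and K2CO3 is too weak to alkylate the ketone.

Step 2
Reactants: 3 3-(3,4-dihydroxyphenyl)propanoic acid (dihydrocaffeic acid)
Product: 4 benzyl 3-[3,4-bis(benzyloxy)phenyl]propanoate
Conditions: BnBr (3.5 equiv), K2CO3 (4.5 equiv), DMF, 60 °C, N2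
Reagents that add atoms: benzyl bromide, BrCc1ccccc1
Why: Williamson etherification and carboxylate O-alkylation benzylate all three acidic OH groups in one operation, and N2 keeps the catecholate from air oxidation.

Step 3
Reactants: 4 benzyl 3-[3,4-bis(benzyloxy)phenyl]propanoate
Product: 6 3-[3,4-bis(benzyloxy)phenyl]propanal, via aluminium hemiacetal 5 (not isolated)
Conditions: i-Bu2AlH (1.1 equiv), toluene, −78 °C; then aq. potassium sodium tartrate
Reagents that add atoms: none
Why: Partial ester reduction; the tetrahedral aluminium hemiacetal 5 is stable at −78 °C and collapses only on quench, so reduction stops at the aldehyde.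

Step 4
Reactants: 2 4-[4-(benzyloxy)phenyl]butan-2-one; 6 3-[3,4-bis(benzyloxy)phenyl]propanal
Product: 8 (4E)-7-[3,4-bis(benzyloxy)phenyl]-1-[4-(benzyloxy)phenyl]hept-4-en-3-one, via racemic aldol 7 (not isolated)
Conditions: pyrrolidine (0.5 equiv), AcOH (0.5 equiv), THF, 23 °C; 6 added over 4 h to 2 (1.5 equiv), then 16 h
Reagents that add atoms: none
Why: Amine-catalysed cross-aldol condensation; the less substituted enamine of the methyl ketone adds to the slowly fed aldehyde, and E1cB loss of water gives the more stable E-enone.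

Step 5
Reactants: 8 (4E)-7-[3,4-bis(benzyloxy)phenyl]-1-[4-(benzyloxy)phenyl]hept-4-en-3-one
Product: 9 (5R)-7-[3,4-bis(benzyloxy)phenyl]-1-[4-(benzyloxy)phenyl]-5-(tert-butylperoxy)heptan-3-one
Conditions: t-BuOOH (5.5 M in decane, 1.5 equiv), 9-amino-9-deoxy-epi-quinine (10 mol %), CF3CO2H (30 mol %), toluene, 0 °C, 48 h
Reagents that add atoms: tert-butyl hydroperoxide, CC(C)(C)OO
Why: Asymmetric oxa-Michael addition (conjugate peroxidation) under iminium-ion catalysis; the protonated quinuclidine holds t-BuOOH by a hydrogen bond and passes it to the Re face of C3, forming the key C3–O bond as R, while 0 °C and the poor tert-butoxide leaving group hold back closure to the epoxide.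

Step 6
Reactants: 9 (5R)-7-[3,4-bis(benzyloxy)phenyl]-1-[4-(benzyloxy)phenyl]-5-(tert-butylperoxy)heptan-3-one
Product: 13 (3R,5R)-1-[3,4-bis(benzyloxy)phenyl]-7-[4-(benzyloxy)phenyl]-5-hydroxyheptan-3-yl acetate, via samarium aldolate 10 (not isolated), via samarium hemiacetal alkoxide 11 (not isolated), via samarium carbinolate 12 (not isolated)
Conditions: SmI2 (2.2 equiv, 0.1 M in THF, added until the blue colour persists), THF, −78 °C, 15 min; then MeCHO (10 equiv), −78 → −10 °C, 2 h; sat. aq. NaHCO3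
Reagents that add atoms: acetaldehyde, CC=O
Why: Proposed new method: reductive Evans–Tishchenko reaction of a β-peroxy ketone; divalent samarium, chelated by the ketone oxygen and the inner peroxide oxygen, cleaves the weak O–O bond by two one-electron transfers and leaves the C3 oxygen as the trivalent samarium aldolate 10 (beside t-BuOSmI2, which has no α-hydrogen to donate); acetaldehyde then adds to give the hemiacetal alkoxide 11, and a chelated chair-like transition state passes its hydride intramolecularly to the ketone face that gives the 1,3-anti carbinolate 12, so one operation unmasks the C3–O bond, acetylates that oxygen only and sets C5 as R; the closest known reaction types are the SmI2-catalysed Evans–Tishchenko reduction of free β-hydroxy ketones and the SmI2 reduction of dialkyl peroxides to alcohols, which have not been combined on a β-peroxy ketone.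

Step 7
Reactants: 13 (3R,5R)-1-[3,4-bis(benzyloxy)phenyl]-7-[4-(benzyloxy)phenyl]-5-hydroxyheptan-3-yl acetate
Product: 14 (3R,5R)-1-(3,4-dihydroxyphenyl)-5-hydroxy-7-(4-hydroxyphenyl)heptan-3-yl acetate
Conditions: H2 (1 atm), 10% Pd/C, EtOAc–EtOH 1:1, 23 °C; filtration under N2
Reagents that add atoms: none
Why: Catalytic hydrogenolysis of three aryl benzyl ethers; C3 and C5 are neither benzylic nor allylic, so their C–O bonds and configurations persist, and the neutral medium avoids 1,3-acetyl migration.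

## Compound list
1 | 4-(4-hydroxyphenyl)butan-2-one | CC(=O)CCc1ccc(O)cc1 | starting material
2 | 4-[4-(benzyloxy)phenyl]butan-2-one | CC(=O)CCc1ccc(OCc2ccccc2)cc1 | intermediate
3 | 3-(3,4-dihydroxyphenyl)propanoic acid | OC(=O)CCc1ccc(O)c(O)c1 | starting material
4 | benzyl 3-[3,4-bis(benzyloxy)phenyl]propanoate | O=C(CCc1ccc(OCc2ccccc2)c(OCc2ccccc2)c1)OCc1ccccc1 | intermediate
5 | {1-(benzyloxy)-3-[3,4-bis(benzyloxy)phenyl]propoxy}diisobutylaluminium (aluminium hemiacetal) | CC(C)C[Al](CC(C)C)OC(CCc1ccc(OCc2ccccc2)c(OCc2ccccc2)c1)OCc1ccccc1 | intermediate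
6 | 3-[3,4-bis(benzyloxy)phenyl]propanal | O=CCCc1ccc(OCc2ccccc2)c(OCc2ccccc2)c1 | intermediate
7 | racemic 7-[3,4-bis(benzyloxy)phenyl]-1-[4-(benzyloxy)phenyl]-5-hydroxyheptan-3-one | OC(CCc1ccc(OCc2ccccc2)c(OCc2ccccc2)c1)CC(=O)CCc1ccc(OCc2ccccc2)cc1 | intermediate
8 | (4E)-7-[3,4-bis(benzyloxy)phenyl]-1-[4-(benzyloxy)phenyl]hept-4-en-3-one | O=C(CCc1ccc(OCc2ccccc2)cc1)/C=C/CCc1ccc(OCc2ccccc2)c(OCc2ccccc2)c1 | intermediate
9 | (5R)-7-[3,4-bis(benzyloxy)phenyl]-1-[4-(benzyloxy)phenyl]-5-(tert-butylperoxy)heptan-3-one | CC(C)(C)OO[C@H](CCc1ccc(OCc2ccccc2)c(OCc2ccccc2)c1)CC(=O)CCc1ccc(OCc2ccccc2)cc1 | intermediate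
10 | (5R)-7-[3,4-bis(benzyloxy)phenyl]-1-[4-(benzyloxy)phenyl]-5-(diiodosamariooxy)heptan-3-one | I[Sm](I)O[C@H](CCc1ccc(OCc2ccccc2)c(OCc2ccccc2)c1)CC(=O)CCc1ccc(OCc2ccccc2)cc1 | intermediate
11 | (5R)-7-[3,4-bis(benzyloxy)phenyl]-1-[4-(benzyloxy)phenyl]-5-[1-(diiodosamariooxy)ethoxy]heptan-3-one (hemiacetal carbon unassigned) | CC(O[Sm](I)I)O[C@H](CCc1ccc(OCc2ccccc2)c(OCc2ccccc2)c1)CC(=O)CCc1ccc(OCc2ccccc2)cc1 | intermediate
12 | (3R,5R)-1-[3,4-bis(benzyloxy)phenyl]-7-[4-(benzyloxy)phenyl]-5-(diiodosamariooxy)heptan-3-yl acetate | CC(=O)O[C@H](CCc1ccc(OCc2ccccc2)c(OCc2ccccc2)c1)C[C@H](O[Sm](I)I)CCc1ccc(OCc2ccccc2)cc1 | intermediate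
13 | (3R,5R)-1-[3,4-bis(benzyloxy)phenyl]-7-[4-(benzyloxy)phenyl]-5-hydroxyheptan-3-yl acetate | CC(=O)O[C@H](CCc1ccc(OCc2ccccc2)c(OCc2ccccc2)c1)C[C@H](O)CCc1ccc(OCc2ccccc2)cc1 | intermediate
14 | (3R,5R)-1-(3,4-dihydroxyphenyl)-5-hydroxy-7-(4-hydroxyphenyl)heptan-3-yl acetate | CC(=O)O[C@H](CCc1ccc(O)c(O)c1)C[C@H](O)CCc1ccc(O)cc1 | target

## Count and risks
Total step count: 7.
Longest linear sequence: 6 steps (3 → 4 → 6 → 8 → 9 → 13 → 14).

**Step 6 (the proposed new step).** Three failure modes are foreseen: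
- An alkoxyl radical at the C3 oxygen could undergo β-scission.
- Aldolate 10 could undergo retro-aldol before acetaldehyde arrives.
- The acetyl group could migrate within carbinolate 12.

The fallback uses known chemistry only. It sets out from 9 and comes back at 13. Activated Zn dust in AcOH–THF (23 to 40 °C) cleaves the O–O bond by a two-electron path to give (5R)-7-[3,4-bis(benzyloxy)phenyl]-1-[4-(benzyloxy)phenyl]-5-hydroxyheptan-3-one F3, which is isolated. The classical catalytic Evans–Tishchenko reduction (SmI2 0.3 equiv, MeCHO 10 equiv, THF, −10 °C) then gives 13 with the same 1,3-anti outcome.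

**Step 5.** The peroxide-to-epoxide ratio and the enantiomeric excess may drop on this long-chain ketone. The fallback sets out from 8 and comes back at 13.
- Copper-catalysed asymmetric conjugate borylation forms a C–B bond first. Conditions: CuCl 3 mol %, NaOt-Bu 3 mol %, (R)-1-[(S)-2-(diphenylphosphino)ferrocenyl]ethyldicyclohexylphosphine or its enantiomer, whichever gives 5R, B2pin2, MeOH, THF, 23 °C.
- The product is (5R)-7-[3,4-bis(benzyloxy)phenyl]-1-[4-(benzyloxy)phenyl]-5-(4,4,5,5-tetramethyl-1,3,2-dioxaborolan-2-yl)heptan-3-one F2.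
- NaBO3·4H2O in THF–H2O oxidises C–B to C–O with retention and gives the hydroxy ketone F3.
- The catalytic Evans–Tishchenko reduction described above then leads to 13.

**Step 4.** Aldehyde 6 can self-condense through its own enamine. The fallback sets out from 2 and 6 and comes back at 8.
- The kinetic lithium enolate of 2 (LiN(i-Pr)2, THF, −78 °C) is formed first and adds to 6 in a directed aldol reaction, giving the racemic aldol 7, this time isolated.
- MsCl/Et3N in CH2Cl2 at 0 °C converts 7 into racemic 1-[3,4-bis(benzyloxy)phenyl]-7-[4-(benzyloxy)phenyl]-5-oxoheptan-3-yl methanesulfonate F1.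
- DBU at 23 °C eliminates F1 to the E-enone 8.

## Further compounds
F1 | step 4 | racemic 1-[3,4-bis(benzyloxy)phenyl]-7-[4-(benzyloxy)phenyl]-5-oxoheptan-3-yl methanesulfonate | CS(=O)(=O)OC(CCc1ccc(OCc2ccccc2)c(OCc2ccccc2)c1)CC(=O)CCc1ccc(OCc2ccccc2)cc1
F2 | step 5 | (5R)-7-[3,4-bis(benzyloxy)phenyl]-1-[4-(benzyloxy)phenyl]-5-(4,4,5,5-tetramethyl-1,3,2-dioxaborolan-2-yl)heptan-3-one | CC1(C)OB(OC1(C)C)[C@H](CCc2ccc(OCc3ccccc3)c(OCc3ccccc3)c2)CC(=O)CCc2ccc(OCc3ccccc3)cc2
F3 | step 6 | (5R)-7-[3,4-bis(benzyloxy)phenyl]-1-[4-(benzyloxy)phenyl]-5-hydroxyheptan-3-one | O[C@H](CCc1ccc(OCc2ccccc2)c(OCc2ccccc2)c1)CC(=O)CCc1ccc(OCc2ccccc2)cc1
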